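**Plan**
- Retrosynthesis: after removal of two MOM acetals, ring C is opened at O1–C2 (taking the C3 hydroxyl with it) and the chalcone Cα=Cβ bond is cut by retro-aldol. This gives a ring A acetophenone and 2,2-dimethyl-2H-chromene-7-carbaldehyde (ring B with its fused pyran).
- The two aryl–CH2 bonds C6–C1'' and C8–C1'' are cut last, each back to a 2-methylbut-3-en-2-yl ether on the neighbouring oxygen (the future O5 and O1).
- Enabling feature: in ring A, C6 is ortho to the C5 oxygen and C8 is ortho to the ring oxygen on C8a. The other ortho position of both oxygens is C4a, which bears the carbonyl carbon C4, so each ether can pass its prenyl group to one carbon only.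
- Forward: phloroacetophenone is masked at the para oxygen, O-alkylated twice, semihydrogenated and rearranged. The pyran of ring B is made separately by oxa-6π electrocyclisation. Aldol condensation joins the halves, ring C is closed last by oxidative cyclisation, and the acetals are removed.
- Stereochemistry: the target has no stereocentre. The E chalcone and the racemic or trans intermediates are erased when ring C becomes aromatic.

Key step: step 4

Assumption: anhydrous 1 (the commercial monohydrate, dried), chloride 3 and a THF solution of Grignard reagent 12 are taken as purchasable; racemic intermediates are drawn as one enantiomer.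

**Step 1**
Reactants: 1 2,4,6-trihydroxyacetophenone
Product: 2 1-[2,6-dihydroxy-4-(methoxymethoxy)phenyl]ethanone
Conditions: MOMCl (1.0 equiv), i-Pr2NEt (1.1 equiv), THF–CH2Cl2, 0 °C
Reagents that add atoms: chloromethyl methyl ether (MOMCl), COCCl
Why: Williamson-type O-alkylation should take the C4 hydroxyl first, because it is the most acidic (para to the acetyl group) and the only one that does not flank the carbonyl chelate, and one equivalent of reagent at 0 °C limits further alkylation.

**Step 2**
Reactants: 2 1-[2,6-dihydroxy-4-(methoxymethoxy)phenyl]ethanone; 3 3-chloro-3-methylbut-1-yne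
Product: 5 1-[4-(methoxymethoxy)-2,6-bis(2-methylbut-3-yn-2-yloxy)phenyl]ethanone, via mono-ether 4 (not isolated)
Conditions: 3 (3 equiv), DBU (3.5 equiv), CuCl2·2H2O (2 mol %), MeCN, 0 °C to rt
Reagents that add atoms: none
Why: Copper-catalysed propargylic etherification (substitution of the tertiary propargylic chloride through a copper acetylide/allenylidene species) should alkylate both DBU-generated phenoxides at oxygen on the tertiary carbon, the excess of chloride and base carrying mono-ether 4 on to the bis-ether.

**Step 3**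
Reactants: 5 1-[4-(methoxymethoxy)-2,6-bis(2-methylbut-3-yn-2-yloxy)phenyl]ethanone
Product: 7 1-[4-(methoxymethoxy)-2,6-bis(2-methylbut-3-en-2-yloxy)phenyl]ethanone, via ene–yne ether 6 (not isolated)
Conditions: H2 (1 atm), Pd/CaCO3 poisoned with Pb(OAc)2, quinoline, EtOAc, rt, stopped after 2 equiv H2
Reagents that add atoms: none
Why: Lindlar-type semihydrogenation over lead-poisoned palladium stops at the alkene for terminal alkynes, so both ethynyl groups should become vinyl groups by way of 6 while the aryl ketone and the acetal stay untouched.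

**Step 4**
Reactants: 7 1-[4-(methoxymethoxy)-2,6-bis(2-methylbut-3-en-2-yloxy)phenyl]ethanone
Product: 9 1-[2,6-dihydroxy-4-(methoxymethoxy)-3,5-bis(3-methylbut-2-enyl)phenyl]ethanone, via mono-rearranged phenol 8 (not isolated)
Conditions: PhNEt2, 130 °C, argon
Reagents that add atoms: none
Why: Each aryl 2-methylbut-3-en-2-yl ether should undergo a concerted, chair-like [3,3]-sigmatropic shift in which the terminal CH2 of the allyl unit bonds to the free ortho carbon as the O–C(CH3)2 bond breaks, and proton transfer then re-aromatises the ring, giving first 8 and then 9. The closest known reaction is the thermal ortho-Claisen rearrangement of aryl 1,1-dimethylallyl ethers to ortho-prenylphenols, which the gem-dimethyl group accelerates and in which allyl inversion turns the tertiary ether into the linear prenyl group. No ring is closed and no stereocentre is formed. The step needs regioselectivity, and the substrate secures it: the only other ortho position of either ether oxygen is C1, which carries the acetyl group and cannot re-aromatise after migration, so each oxygen delivers exactly one prenyl group, to C3 and to C5. The basic solvent should keep the liberated chelated phenols from acid-promoted cyclisation onto the new prenyl groups, and the C4 acetal is inert.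

**Step 5**
Reactants: 9 1-[2,6-dihydroxy-4-(methoxymethoxy)-3,5-bis(3-methylbut-2-enyl)phenyl]ethanone
Product: 10 1-[2-hydroxy-4,6-bis(methoxymethoxy)-3,5-bis(3-methylbut-2-enyl)phenyl]ethanone
Conditions: MOMCl (1.2 equiv), i-Pr2NEt (1.5 equiv), CH2Cl2, 0 °C to rt
Reagents that add atoms: chloromethyl methyl ether (MOMCl), COCCl
Why: Williamson-type O-alkylation of one of the two equivalent hydroxyls should stop after the first MOM group, because the remaining hydroxyl is then locked in the hydrogen-bonded chelate with the acetyl carbonyl and flanked by a prenyl group; it stays free as the nucleophile for ring C.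

**Step 6**
Reactants: 11 4-bromo-2-hydroxybenzaldehyde; 12 2-methylprop-1-enylmagnesium bromide
Product: 13 5-bromo-2-(1-hydroxy-3-methylbut-2-enyl)phenol (racemic)
Conditions: 12 (2.5 equiv), THF, −20 °C to rt; then H2O
Reagents that add atoms: none
Why: Grignard 1,2-addition: the first equivalent deprotonates the phenol and the second adds to the aldehyde of the magnesium phenoxide, giving the benzylic, allylic alcohol as a racemate whose stereocentre is removed in the next step.

**Step 7**
Reactants: 13 5-bromo-2-(1-hydroxy-3-methylbut-2-enyl)phenol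
Product: 15 7-bromo-2,2-dimethyl-2H-chromene, via ortho-quinone methide 14 (not isolated)
Conditions: PPTS (5 mol %), PhMe, 80 °C
Reagents that add atoms: none
Why: Acid-catalysed dehydration of the doubly activated alcohol gives ortho-quinone methide 14, whose Z isomer closes the pyran ring by thermal oxa-6π electrocyclisation, restoring the aromatic ring and placing the bromine at C7 of the chromene.

**Step 8**
Reactants: 15 7-bromo-2,2-dimethyl-2H-chromene
Product: 17 2,2-dimethyl-2H-chromene-7-carbaldehyde, via aryllithium 16 (not isolated)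
Conditions: n-BuLi (1.1 equiv), THF, −78 °C; DMF (2 equiv), −78 to 0 °C; then H2O
Reagents that add atoms: N,N-dimethylformamide (DMF), CN(C)C=O
Why: Bromine–lithium exchange at −78 °C outruns any deprotonation of the chromene, and formylation of aryllithium 16 with DMF followed by hydrolytic work-up should give the aldehyde.

**Step 9**
Reactants: 10 1-[2-hydroxy-4,6-bis(methoxymethoxy)-3,5-bis(3-methylbut-2-enyl)phenyl]ethanone; 17 2,2-dimethyl-2H-chromene-7-carbaldehyde
Product: 19 (E)-3-(2,2-dimethyl-2H-chromen-7-yl)-1-[2-hydroxy-4,6-bis(methoxymethoxy)-3,5-bis(3-methylbut-2-enyl)phenyl]prop-2-en-1-one, via aldol adduct 18 (not isolated)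
Conditions: KOH (aq., excess), EtOH, rt
Reagents that add atoms: none
Why: Claisen–Schmidt condensation: the ketone enolate adds to the non-enolisable aldehyde and aldol 18 loses water by E1cB elimination to give the conjugated E enone under thermodynamic control, the MOM ethers, prenyl groups and chromene being inert to hydroxide.

**Step 10**
Reactants: 19 (E)-3-(2,2-dimethyl-2H-chromen-7-yl)-1-[2-hydroxy-4,6-bis(methoxymethoxy)-3,5-bis(3-methylbut-2-enyl)phenyl]prop-2-en-1-one
Product: 21 2-(2,2-dimethyl-2H-chromen-7-yl)-3-hydroxy-5,7-bis(methoxymethoxy)-6,8-bis(3-methylbut-2-enyl)-4H-chromen-4-one, via trans-dihydroflavonol 20 (not isolated)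
Conditions: 30% aq. H2O2 (excess), NaOH (aq.), MeOH, 0 °C to rt
Reagents that add atoms: hydrogen peroxide, OO
Why: Algar–Flynn–Oyamada reaction: hydroperoxide anion oxidises the enone while the 2'-phenoxide closes ring C at the β-carbon to give trans-dihydroflavonol 20, which is dehydrogenated in the same medium to the flavonol; the nucleophilic oxidant should leave the isolated prenyl and the styrene-type chromene double bonds alone.

**Step 11**
Reactants: 21 2-(2,2-dimethyl-2H-chromen-7-yl)-3-hydroxy-5,7-bis(methoxymethoxy)-6,8-bis(3-methylbut-2-enyl)-4H-chromen-4-one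
Product: 23 target, via 7-O-MOM flavonol 22 (not isolated)
Conditions: 3 M aq. HCl, MeOH, 50 °C
Reagents that add atoms: none
Why: Acid-catalysed acetal methanolysis should remove the peri C5 MOM group first (giving 22) and then the hindered C7 one, the moderate acid strength and temperature being chosen to keep the prenyl groups from cyclising onto the neighbouring phenols.

**Compound list**
1 | 2,4,6-trihydroxyacetophenone | CC(=O)c1c(O)cc(O)cc1O | starting material
2 | 1-[2,6-dihydroxy-4-(methoxymethoxy)phenyl]ethanone | CC(=O)c1c(O)cc(OCOC)cc1O | intermediate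
3 | 3-chloro-3-methylbut-1-yne | CC(C)(Cl)C#C | starting material
4 | 1-[2-hydroxy-4-(methoxymethoxy)-6-(2-methylbut-3-yn-2-yloxy)phenyl]ethanone | CC(=O)c1c(O)cc(OCOC)cc1OC(C)(C)C#C | intermediate (not isolated)
5 | 1-[4-(methoxymethoxy)-2,6-bis(2-methylbut-3-yn-2-yloxy)phenyl]ethanone | CC(=O)c1c(OC(C)(C)C#C)cc(OCOC)cc1OC(C)(C)C#C | intermediate
6 | 1-[4-(methoxymethoxy)-2-(2-methylbut-3-en-2-yloxy)-6-(2-methylbut-3-yn-2-yloxy)phenyl]ethanone | CC(=O)c1c(OC(C)(C)C=C)cc(OCOC)cc1OC(C)(C)C#C | intermediate (not isolated)
7 | 1-[4-(methoxymethoxy)-2,6-bis(2-methylbut-3-en-2-yloxy)phenyl]ethanone | CC(=O)c1c(OC(C)(C)C=C)cc(OCOC)cc1OC(C)(C)C=C | intermediate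
8 | 1-[2-hydroxy-4-(methoxymethoxy)-6-(2-methylbut-3-en-2-yloxy)-3-(3-methylbut-2-enyl)phenyl]ethanone | CC(=O)c1c(O)c(CC=C(C)C)c(OCOC)cc1OC(C)(C)C=C | intermediate (not isolated)
9 | 1-[2,6-dihydroxy-4-(methoxymethoxy)-3,5-bis(3-methylbut-2-enyl)phenyl]ethanone | CC(=O)c1c(O)c(CC=C(C)C)c(OCOC)c(CC=C(C)C)c1O | intermediate
10 | 1-[2-hydroxy-4,6-bis(methoxymethoxy)-3,5-bis(3-methylbut-2-enyl)phenyl]ethanone | CC(=O)c1c(O)c(CC=C(C)C)c(OCOC)c(CC=C(C)C)c1OCOC | intermediate
11 | 4-bromo-2-hydroxybenzaldehyde | O=Cc1ccc(Br)cc1O | starting material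
12 | 2-methylprop-1-enylmagnesium bromide | CC(C)=C[Mg]Br | starting material
13 | 5-bromo-2-(1-hydroxy-3-methylbut-2-enyl)phenol (racemic) | CC(C)=CC(O)c1ccc(Br)cc1O | intermediate
14 | (6Z)-3-bromo-6-(3-methylbut-2-enylidene)cyclohexa-2,4-dien-1-one | CC(C)=C/C=C1/C=CC(Br)=CC1=O | intermediate (not isolated)
15 | 7-bromo-2,2-dimethyl-2H-chromene | CC1(C)C=Cc2ccc(Br)cc2O1 | intermediate
16 | (2,2-dimethyl-2H-chromen-7-yl)lithium | [Li]c1ccc2c(c1)OC(C)(C)C=C2 | intermediate (not isolated)
17 | 2,2-dimethyl-2H-chromene-7-carbaldehyde | CC1(C)C=Cc2ccc(C=O)cc2O1 | intermediate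
18 | 3-(2,2-dimethyl-2H-chromen-7-yl)-3-hydroxy-1-[2-hydroxy-4,6-bis(methoxymethoxy)-3,5-bis(3-methylbut-2-enyl)phenyl]propan-1-one (racemic) | O=C(CC(O)c1ccc2c(c1)OC(C)(C)C=C2)c1c(O)c(CC=C(C)C)c(OCOC)c(CC=C(C)C)c1OCOC | intermediate (not isolated)
19 | (E)-3-(2,2-dimethyl-2H-chromen-7-yl)-1-[2-hydroxy-4,6-bis(methoxymethoxy)-3,5-bis(3-methylbut-2-enyl)phenyl]prop-2-en-1-one | O=C(/C=C/c1ccc2c(c1)OC(C)(C)C=C2)c1c(O)c(CC=C(C)C)c(OCOC)c(CC=C(C)C)c1OCOC | intermediate
20 | (2R*,3R*)-2-(2,2-dimethyl-2H-chromen-7-yl)-3-hydroxy-5,7-bis(methoxymethoxy)-6,8-bis(3-methylbut-2-enyl)chroman-4-one (racemic trans, one enantiomer drawn) | O=C1c2c(OCOC)c(CC=C(C)C)c(OCOC)c(CC=C(C)C)c2O[C@H](c2ccc3c(c2)OC(C)(C)C=C3)[C@H]1O | intermediate (not isolated)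
21 | 2-(2,2-dimethyl-2H-chromen-7-yl)-3-hydroxy-5,7-bis(methoxymethoxy)-6,8-bis(3-methylbut-2-enyl)-4H-chromen-4-one | CC(C)=CCc1c(OCOC)c(CC=C(C)C)c2oc(-c3ccc4c(c3)OC(C)(C)C=C4)c(O)c(=O)c2c1OCOC | intermediate
22 | 2-(2,2-dimethyl-2H-chromen-7-yl)-3,5-dihydroxy-7-(methoxymethoxy)-6,8-bis(3-methylbut-2-enyl)-4H-chromen-4-one | CC(C)=CCc1c(OCOC)c(CC=C(C)C)c2oc(-c3ccc4c(c3)OC(C)(C)C=C4)c(O)c(=O)c2c1O | intermediate (not isolated)
23 | 2-(2,2-dimethyl-2H-chromen-7-yl)-3,5,7-trihydroxy-6,8-bis(3-methylbut-2-enyl)-4H-chromen-4-one | CC(C)=CCc1c(O)c(CC=C(C)C)c2oc(-c3ccc4c(c3)OC(C)(C)C=C4)c(O)c(=O)c2c1O | target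

**Count**
Total steps: 11. Longest linear sequence: 8 steps (steps 1–5 and 9–11); the ring B arm (steps 6–8) is convergent.

**Steps most likely to fail**

Step 2. After the first etherification the remaining hydroxyl sits in the hydrogen-bonded chelate with the acetyl carbonyl and next to a bulky tertiary ether. The second O-alkylation may therefore stall while the tertiary chloride is lost to elimination. The fallback delivers the two allyl units one after the other, so that every etherification takes place on a 2,6-dihydroxyacetophenone in which one hydroxyl is always outside the chelate. It sets out from 2: with 1.1 equiv of 3 under the same copper catalysis the reaction is stopped at mono-ether 4, which is now isolated. Semihydrogenation over Pd/CaCO3 poisoned with Pb(OAc)2 should give 1-[2-hydroxy-4-(methoxymethoxy)-6-(2-methylbut-3-en-2-yloxy)phenyl]ethanone F1. Heating in PhNEt2 should move its allyl unit to C3 and give 1-[2,6-dihydroxy-4-(methoxymethoxy)-3-(3-methylbut-2-enyl)phenyl]ethanone F2. A second copper-catalysed etherification with 3 should select the hydroxyl next to the unsubstituted C5, the other being buttressed between acetyl and prenyl, to give 1-[2-hydroxy-4-(methoxymethoxy)-3-(3-methylbut-2-enyl)-6-(2-methylbut-3-yn-2-yloxy)phenyl]ethanone F3. Semihydrogenation of F3 leads to 8, where the fallback comes back to the route, and heating as in step 4 carries 8 on to 9.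

Step 10. The 6'-alkoxy group twists the enone, and the phenoxide may then close a five-membered instead of the six-membered ring (the aurone pathway), or the oxidation may stop before ring C is aromatic. The fallback separates epoxidation from ring closure and closes the ring under acid, where attack at the benzylic carbon is favoured. It sets out from 19: NaH and MOMCl in DMF at 0 °C should cap the chelated phenol to give (E)-3-(2,2-dimethyl-2H-chromen-7-yl)-1-[2,4,6-tris(methoxymethoxy)-3,5-bis(3-methylbut-2-enyl)phenyl]prop-2-en-1-one F4. Weitz–Scheffer epoxidation (30% aq. H2O2, NaOH, MeOH–THF, 0 °C) should give racemic trans-[3-(2,2-dimethyl-2H-chromen-7-yl)oxiran-2-yl][2,4,6-tris(methoxymethoxy)-3,5-bis(3-methylbut-2-enyl)phenyl]methanone F5. Treatment with 3 M HCl in MeOH at 50 °C should remove the three acetals and let the freed 2'-phenol open the epoxide at the benzylic carbon with inversion, giving racemic trans-2-(2,2-dimethyl-2H-chromen-7-yl)-3,5,7-trihydroxy-6,8-bis(3-methylbut-2-enyl)chroman-4-one F6. Dehydrogenation of F6 with cold alkaline H2O2 (NaOH, MeOH, 0 °C), the second stage of the Algar–Flynn–Oyamada sequence, comes back to the route at 23, so that step 11 is not needed.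

Step 4. The tertiary allylic ethers may fragment with loss of the C5 unit before the sigmatropic shift, the second shift may lag behind the first, or a freed phenol may add to its neighbouring prenyl double bond at the reaction temperature. The fallback gives up the oxygen-to-carbon transfer and makes the two aryl–CH2 bonds by direct C-alkylation. It sets out from 2, which is treated with 1-bromo-3-methylbut-2-ene (2.2 equiv) and DBU in THF at 0 °C to rt. The phenoxide of the acylphloroglucinol should react as a carbon nucleophile at its only two free ring positions, C3 and C5, and the fallback comes back to the route at 9 after separation from O-alkylated material. It makes no compound outside the list (F0).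

**Further compounds**
F1 | step 2 | 1-[2-hydroxy-4-(methoxymethoxy)-6-(2-methylbut-3-en-2-yloxy)phenyl]ethanone | CC(=O)c1c(O)cc(OCOC)cc1OC(C)(C)C=C
F2 | step 2 | 1-[2,6-dihydroxy-4-(methoxymethoxy)-3-(3-methylbut-2-enyl)phenyl]ethanone | CC(=O)c1c(O)c(CC=C(C)C)c(OCOC)cc1O
F3 | step 2 | 1-[2-hydroxy-4-(methoxymethoxy)-3-(3-methylbut-2-enyl)-6-(2-methylbut-3-yn-2-yloxy)phenyl]ethanone | CC(=O)c1c(O)c(CC=C(C)C)c(OCOC)cc1OC(C)(C)C#C
F4 | step 10 | (E)-3-(2,2-dimethyl-2H-chromen-7-yl)-1-[2,4,6-tris(methoxymethoxy)-3,5-bis(3-methylbut-2-enyl)phenyl]prop-2-en-1-one | O=C(/C=C/c1ccc2c(c1)OC(C)(C)C=C2)c1c(OCOC)c(CC=C(C)C)c(OCOC)c(CC=C(C)C)c1OCOC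
F5 | step 10 | trans-[3-(2,2-dimethyl-2H-chromen-7-yl)oxiran-2-yl][2,4,6-tris(methoxymethoxy)-3,5-bis(3-methylbut-2-enyl)phenyl]methanone (racemic, one enantiomer drawn) | O=C(c1c(OCOC)c(CC=C(C)C)c(OCOC)c(CC=C(C)C)c1OCOC)[C@H]2O[C@@H]2c3ccc4c(c3)OC(C)(C)C=C4
F6 | step 10 | (2R*,3R*)-2-(2,2-dimethyl-2H-chromen-7-yl)-3,5,7-trihydroxy-6,8-bis(3-methylbut-2-enyl)chroman-4-one (racemic trans, one enantiomer drawn) | O=C1c2c(O)c(CC=C(C)C)c(O)c(CC=C(C)C)c2O[C@H](c2ccc3c(c2)OC(C)(C)C=C3)[C@H]1O
F0 | step 4 | none | none
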